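# Proposed synthesis of CNP0508988.1 by an interrupted vinylketene–siloxyalkyne annulation

**Compound numbers used throughout.** 1 diethyl malonate; 2 prenyl bromide; 3 diprenylmalonate; 4 diprenylmalonic acid; 5 diprenylacetic acid; 6 ethoxyacetylene; 7 acid chloride; 8 diprenylketene; 9 3-ethoxycyclobutenone; 10 carbinol; 11 3-methyl-4,4-diprenylcyclobutenone; 12 2-bromo-6-methoxybenzaldehyde; 13 (S)-tert-butanesulfinamide; 14 sulfinimine; 15 (trimethylsilyl)acetylene; 16 alkynyl Grignard reagent; 17 sulfinamide; 18 amine hydrochloride; 19 silylalkynyl lactam; 20 ethynyl lactam; 21 lithium ynolate; 22 siloxyalkyne; 23 vinylketene; 24 4-alkenylcyclobutenone; 25 dienylketene; 26 silyl ether of the target; 27 target.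

**Locants.** Ring A is the benzene ring and ring B the γ-lactam of the isoindolinone (C1 carbonyl, N2, C3 methine, C4 bearing OMe). Ring C is the carbocycle on C3: C1' (bonded to C3), C2' (OH), C3' (H), C4' (CH3), C5' (two prenyl groups), C6' (C=O).

## Analysis of the target

Target 27 joins a 4-methoxyisoindolin-1-one (rings A and B) through C3 to C1' of ring C, a 2-hydroxy-4-methyl-6-oxocyclohexa-1,3-dienyl unit whose C5' is quaternary and carries two prenyl groups. The only stereocenter is C3 (S), a methine that is benzylic, α to the lactam nitrogen and bonded to the central carbon of a vinylogous acid (C2'–OH, C6'=O). This makes C3 the sensitive point. With base, the enolate of ring C can expel the lactam nitrogen (retro-aza-Michael). With acid, the C3–C1' bond can ionize to an N-acyliminium ion and the dione (retro-Mannich). Either path racemizes. Further sensitive groups are the two acid-labile trisubstituted alkenes, the free N–H, and the dienone itself, since a thermal [3,3] shift of a prenyl group from C5' to C3' would aromatize ring C. The hard part is ring C: it is a dearomatized 5-methylresorcinol with an all-carbon quaternary C5' between C6'=O and the C4' methyl alkene. Making it by alkylating a resorcinol means fighting O- versus C-alkylation, three nucleophilic ring carbons and re-aromatization. The feature the route exploits is that ring C, read as C6'(=O)–C1'=C2'(O)–C3'H=C4'(CH3)–C5'(prenyl)2, is a 6,6-disubstituted cyclohexa-2,4-dienone with oxygen at the carbon β to the carbonyl. That is exactly the dienone through which a vinylketene–ynol ether benzannulation passes, and here it cannot tautomerize to a phenol because C5' has no hydrogen.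

## Retrosynthetic reasoning

**27 to 26.** The C2'–OH is masked as a triisopropylsilyl ether. A vinylogous silyl ester is cleaved by buffered fluoride, so the configurationally labile vinylogous acid is released only in the last step, without acid or base.

**26 to 22 and 11 (key disconnection).** Ring C is cut at C6'–C1' and C2'–C3'; the C6'–C5' bond is broken and re-formed during the step. Going forward, the two alkyne carbons of siloxyalkyne 22 (C1' and C2') are inserted into the C(O)–CH bond of cyclobutenone 11. This happens by 4π opening to vinylketene 23, [2+2] to cyclobutenone 24, 4π opening to dienylketene 25, and 6π closure onto the diprenyl carbon. The cut is made here because it builds the whole of ring C, including the quaternary C5', with every substituent in its final position and oxidation state, from two fragments that contain no ring C at all. It also never requires alkylation of an arene. The gem-diprenyl group, the obstacle for every dearomatization route, becomes the element that stops the benzannulation at the dienone. C3 is a spectator, so its configuration can be set earlier by a reliable auxiliary addition.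

**22 to 20.** The C2'–O bond is cut. Going forward, the lithium acetylide of 20 is oxidized to ynolate 21 and silylated at oxygen with a bulky silyl chloride.

**20 to 19, 17, 14, then 12, 13 and 15.** Ring B is opened at the N2–C1 and C1–C7a bonds (carbonylative closure of an ortho-bromobenzylamine), then at C3–C(alkyne). Going forward, the alkynylmagnesium reagent 16 from 15 adds to the (S)-sulfinimine 14 made from aldehyde 12 and auxiliary 13. This sets C3, and the bromide of 12 then becomes the lactam carbonyl. The OMe of 12 is ortho to the aldehyde, so it ends at C4 as required.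

**11 to 9, then 5 and 6, then 3, 1 and 2.** The methyl of 11 comes from 1,2-addition of a methyl nucleophile to vinylogous ester 9 with carbonyl transposition. 9 is the [2+2] adduct of diprenylketene 8 and 6. 8 comes from acid 5 by way of chloride 7, and 5 from double alkylation of 1 with 2 followed by decarboxylation. The two identical prenyl groups remove any alkene-geometry issue in 23.

## Alternatives that were turned down

**Alternative 1:** (textbook) Disconnection of C3–C1' between an N-acyliminium ion of ring B and the finished ring C. The forward key step is a chiral-phosphoric-acid-catalysed Mannich-type addition of vinylogous acid A2 to the iminium ion from hydroxylactam A1. Turned down for three reasons: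
- It leaves C5' unsolved. A2 is itself only reachable by dearomative double C-prenylation of its aromatic parent, with O/C and site-selectivity problems, so the hardest carbon ends up in the least selective step.
- The adduct of so stabilized an enol forms reversibly under the same Brønsted acid that ionizes A1 (re-ionization of C3–C1'), so the enantiomeric purity would drift toward the racemate.
- The aldimine-type iminium carbon is flanked by the C4 methoxy group, and O-attack by A2 competes.

**Alternative 2:** (biomimetic late dearomatization) Disconnection of both C5'–prenyl bonds. The forward key step is dearomative gem-diprenylation of resorcinol A3 with 2 and base. Turned down for three reasons: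
- The phenoxide of A3 has two oxygens and three nucleophilic ring carbons. After the first C-prenylation the second goes more readily to the remaining unsubstituted carbon, which re-aromatizes, than to the carbon already substituted.
- Base converts the ortho-hydroxybenzyl lactam into an ortho-quinone methide by loss of the amidate, which scrambles C3.
- Enantioenriched A3 costs about as many steps as 22 and buys no selectivity.

**Alternative 3:** (C3–H bond last) Disconnection of C3–H. Triketone amide A4 would be cyclized and dehydrated to ylidene lactam A5, which would be reduced asymmetrically with an organic hydride donor and a chiral acid, or by hydrogenation. Turned down for three reasons: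
- A5 is a tetrasubstituted push–pull alkene (a vinylogous imide with an internal N–H···O=C hydrogen bond). Its N-acyl ketiminium tautomer is negligible, so it is a poor hydride acceptor.
- A hydrogenation catalyst active enough for it would also saturate the prenyl groups and the C3'=C4' alkene.
- A4 needs A2 (the unsolved problem of Alternative 1) plus a regioselective C-acylation by an unsymmetrical 3-methoxyphthaloyl unit at its more hindered carbonyl.

Key step: step 10

**Assumption:** the vinylogous acid of ring C is tautomerically mobile; the tautomer of the target SMILES (C2'–OH, C6'=O) is taken as the resting form and is the one released by cleavage of the C2'–O silyl ether.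

**Remark:** the spatial arrangement at C3 is the same from 17 to 27; the descriptor changes only with substituent priorities (17, 18 R; 19 S; 20–22 R; 24–27 S).

## Route

Step 1
Reactants: 1 diethyl malonate; 2 prenyl bromide (1-bromo-3-methylbut-2-ene)
Product: 3 diethyl 2,2-bis(3-methylbut-2-en-1-yl)malonate
Conditions: NaH (2.3 equiv), 2 (2.3 equiv), THF/DMF, 0 °C to rt
Reagents that add atoms: none
Why: Double SN2 alkylation of the soft malonate carbanion at the primary allylic carbon should give C-alkylation and the unbranched prenyl (not 1,1-dimethylallyl) groups.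

Step 2
Reactants: 3 diethyl 2,2-bis(3-methylbut-2-en-1-yl)malonate
Product: 5 5-methyl-2-(3-methylbut-2-en-1-yl)hex-4-enoic acid, via 2,2-diprenylmalonic acid 4 (not isolated)
Conditions: KOH, EtOH/H2O, reflux; cold 1 M HCl to pH 2; then pyridine, 115 °C
Reagents that add atoms: potassium hydroxide, [K+].[OH-]
Why: Saponification followed by thermal decarboxylation of a disubstituted malonic acid; cold acidification and the pyridine buffer should keep the trisubstituted alkenes from acid-induced lactonization.

Step 3
Reactants: 5 5-methyl-2-(3-methylbut-2-en-1-yl)hex-4-enoic acid; 6 ethoxyacetylene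
Product: 9 3-ethoxy-4,4-bis(3-methylbut-2-en-1-yl)cyclobut-2-en-1-one, via acid chloride 7 (not isolated), via diprenylketene 8 (not isolated)
Conditions: 1-chloro-N,N,2-trimethylprop-1-en-1-amine (Ghosez reagent), CH2Cl2, 0 °C to rt; then 6 (2.5 equiv), Et3N, CH2Cl2, rt to 40 °C
Reagents that add atoms: none
Why: Neutral chloroenamine activation avoids HCl addition to the prenyl groups; dehydrochlorination gives the dialkylketene, which should undergo the regioselective ketene–ynol ether [2+2] (alkyne CH to the ketene carbonyl carbon) known for 3-ethoxycyclobutenones, and an intramolecular ketene–alkene cycloaddition is precluded by the one-carbon tether.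

Step 4
Reactants: 9 3-ethoxy-4,4-bis(3-methylbut-2-en-1-yl)cyclobut-2-en-1-one
Product: 11 3-methyl-4,4-bis(3-methylbut-2-en-1-yl)cyclobut-2-en-1-one, via carbinol 10 (not isolated)
Conditions: MeLi, Et2O, −78 °C; then 1 M HCl, 0 °C
Reagents that add atoms: methyllithium, [Li]C; water, O
Why: 1,2-Addition to the vinylogous ester and brief cold acid hydrolysis/dehydration (carbonyl transposition, the standard way to 3-alkylcyclobutenones) should put the methyl on C3 and leave the diprenyl carbon next to the new carbonyl.

Step 5
Reactants: 12 2-bromo-6-methoxybenzaldehyde; 13 (S)-2-methylpropane-2-sulfinamide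
Product: 14 (S,E)-N-(2-bromo-6-methoxybenzylidene)-2-methylpropane-2-sulfinamide
Conditions: Ti(OEt)4 (2 equiv), THF, 50 °C
Reagents that add atoms: none
Why: Titanium-alkoxide-mediated condensation (Ellman auxiliary) should give the E-sulfinimine; the Lewis acid doubles as water scavenger and copes with the doubly ortho-substituted aldehyde.

Step 6
Reactants: 14 (S,E)-N-(2-bromo-6-methoxybenzylidene)-2-methylpropane-2-sulfinamide; 15 (trimethylsilyl)acetylene
Product: 17 (S)-N-[(1R)-1-(2-bromo-6-methoxyphenyl)-3-(trimethylsilyl)prop-2-yn-1-yl]-2-methylpropane-2-sulfinamide, via alkynylmagnesium bromide 16 (not isolated)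
Conditions: 15, EtMgBr, Et2O, 0 °C to rt; then 14, CH2Cl2, −78 to −20 °C; aq NH4Cl
Reagents that add atoms: none
Why: Ellman sulfinimine addition: in a non-coordinating solvent the Grignard reagent should add through the six-membered chair transition state (magnesium on the sulfinyl oxygen, tert-butyl and the imine aryl group equatorial), which for the (S)-sulfinyl group delivers the alkyne to the face that gives the (R)-carbinamine; the aryl bromide is inert.

Step 7
Reactants: 17 (S)-N-[(1R)-1-(2-bromo-6-methoxyphenyl)-3-(trimethylsilyl)prop-2-yn-1-yl]-2-methylpropane-2-sulfinamide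
Product: 19 (S)-4-methoxy-3-[(trimethylsilyl)ethynyl]isoindolin-1-one, via amine hydrochloride 18 (not isolated)
Conditions: HCl (4 M in dioxane), MeOH, 0 °C; concentrate; then Pd(OAc)2 (5 mol%), Xantphos, CO (1 atm), Et3N, toluene, 80 °C
Reagents that add atoms: carbon monoxide, [C-]#[O+]
Why: Acidic methanolysis removes the sulfinyl group; intramolecular aminocarbonylation (oxidative addition of the aryl bromide to zerovalent palladium, CO insertion, capture of the acylpalladium by the benzylic amine) should close ring B with the carbonyl para-disposed to nothing but meta to OMe as required, and C3 is not involved so its configuration is retained.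

Step 8
Reactants: 19 (S)-4-methoxy-3-[(trimethylsilyl)ethynyl]isoindolin-1-one
Product: 20 (R)-3-ethynyl-4-methoxyisoindolin-1-one
Conditions: K2CO3 (0.3 equiv), MeOH, 0 °C
Reagents that add atoms: none
Why: Base-catalysed methanolysis of the C(sp)–Si bond; catalytic carbonate at 0 °C is far too weak to remove the propargylic C3–H, so neither racemization nor alkyne-to-allene isomerization is expected.

Step 9
Reactants: 20 (R)-3-ethynyl-4-methoxyisoindolin-1-one
Product: 22 (R)-4-methoxy-3-{[(triisopropylsilyl)oxy]ethynyl}isoindolin-1-one, via lithium ynolate 21 (not isolated)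
Conditions: LiN(SiMe3)2 (2.2 equiv), THF, −78 °C; t-BuOOLi (1.2 equiv, from t-BuOOH and LiN(SiMe3)2), −78 to 0 °C; TIPSCl (1.3 equiv), 0 °C; pH 7 buffer
Reagents that add atoms: tert-butyl hydroperoxide (used as t-BuOOLi), CC(C)(C)OO; chlorotriisopropylsilane, CC(C)[Si](Cl)(C(C)C)C(C)C
Why: The amidate acetylide should attack the electrophilic peroxide oxygen of t-BuOOLi (oxenoid oxygen transfer) to give ynolate 21, which the bulky silyl chloride silylates at oxygen (small silyl groups would give a silylketene) much faster than it silylates the hindered lactam amidate, which is reprotonated on work-up; C3–H is not removed from the dianion, so the configuration should hold.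

Step 10
Reactants: 22 (R)-4-methoxy-3-{[(triisopropylsilyl)oxy]ethynyl}isoindolin-1-one; 11 3-methyl-4,4-bis(3-methylbut-2-en-1-yl)cyclobut-2-en-1-one
Product: 26 (S)-4-methoxy-3-{4-methyl-5,5-bis(3-methylbut-2-en-1-yl)-6-oxo-2-[(triisopropylsilyl)oxy]cyclohexa-1,3-dien-1-yl}isoindolin-1-one, via vinylketene 23 (not isolated), via 4-alkenylcyclobutenone 24 (not isolated), via dienylketene 25 (not isolated)
Conditions: 11 (1.5 equiv), toluene (1.0 M in 22), 80 °C, argon, dark
Reagents that add atoms: none
Why: Proposed new method: heating 11 opens the four-membered ring (4π, conrotatory) to vinylketene 23, whose C=C=O unit is captured in a [2+2] by the electron-rich siloxyalkyne 22 (nucleophilic C1' to the ketene carbonyl carbon C6', oxygen-bearing C2' to C3') to give cyclobutenone 24; 24 opens reversibly (4π) to dienylketene 25, and the rotamer with the ketene carbon cis to the dienyl terminus closes by a thermal disrotatory 6π electrocyclization (C6'–C5') to ring C. The closest known reaction type is the Danheiser benzannulation of cyclobutenone-derived vinylketenes with siloxyalkynes, which runs through the same three pericyclic events and the same 2,4-cyclohexadienone, together with the dienylketene-to-cyclohexadienone closure that ends the Dötz reaction when the alkene terminus is fully substituted; what is new is that the terminus C5' carries two prenyl groups and no hydrogen, so the cascade must stop at the dienone instead of a phenol. Ring C is the only ring closed, by 6π electrocyclization of the ketene-terminated triene after a four-membered ring has been made by [2+2] and unmade by 4π opening, so that in sum the two alkyne carbons are inserted into the C6'–C3' bond of 11. No new stereocenter is formed: C5' bears two identical groups, the epimers of 24 at its sp3 ring carbon converge, and C3 of ring B is a spectator whose four bonds are untouched under neutral thermal conditions, so the configuration of 22 should be carried into 26. The step needs (a) the regiochemistry of the [2+2], secured by the polarization of the ynol ether, (b) intermolecular capture of 23 before it cyclizes onto one of its own prenyl alkenes, favoured by the high concentration of the strongly nucleophilic alkyne, (c) capture of the ketene by the alkyne π bond and not by the lactam N–H, a far weaker nucleophile, and (d) a temperature low enough that the product does not undergo a [3,3] prenyl shift to C3'. In one operation it should form C6'–C1' and C2'–C3', restore C6'–C5' as the quaternary junction, and place the oxygen, the methyl and both prenyl groups of ring C in their final positions.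

Step 11
Reactants: 26 (S)-4-methoxy-3-{4-methyl-5,5-bis(3-methylbut-2-en-1-yl)-6-oxo-2-[(triisopropylsilyl)oxy]cyclohexa-1,3-dien-1-yl}isoindolin-1-one
Product: 27 (S)-3-[2-hydroxy-4-methyl-5,5-bis(3-methylbut-2-en-1-yl)-6-oxocyclohexa-1,3-dien-1-yl]-4-methoxyisoindolin-1-one
Conditions: HF·pyridine, excess pyridine, THF, 0 °C; pH 7 phosphate buffer
Reagents that add atoms: none
Why: Fluoride cleavage of the vinylogous silyl ester, the most labile Si–O bond in 26, under buffered near-neutral conditions; neither an enolate (which could expel the lactam nitrogen) nor a strong acid (which could ionize C3–C1') is present, so C3 should stay (S).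

## Compound list

1 | diethyl malonate | CCOC(=O)CC(=O)OCC | starting material
2 | prenyl bromide (1-bromo-3-methylbut-2-ene) | CC(C)=CCBr | starting material
3 | diethyl 2,2-bis(3-methylbut-2-en-1-yl)malonate | CCOC(=O)C(CC=C(C)C)(CC=C(C)C)C(=O)OCC | intermediate
4 | 2,2-bis(3-methylbut-2-en-1-yl)malonic acid | OC(=O)C(CC=C(C)C)(CC=C(C)C)C(O)=O | intermediate (not isolated)
5 | 5-methyl-2-(3-methylbut-2-en-1-yl)hex-4-enoic acid | OC(=O)C(CC=C(C)C)CC=C(C)C | intermediate
6 | ethoxyacetylene | CCOC#C | starting material
7 | 5-methyl-2-(3-methylbut-2-en-1-yl)hex-4-enoyl chloride | ClC(=O)C(CC=C(C)C)CC=C(C)C | intermediate (not isolated)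
8 | bis(3-methylbut-2-en-1-yl)ketene | O=C=C(CC=C(C)C)CC=C(C)C | intermediate (not isolated)
9 | 3-ethoxy-4,4-bis(3-methylbut-2-en-1-yl)cyclobut-2-en-1-one | CCOC1=CC(=O)C1(CC=C(C)C)CC=C(C)C | intermediate
10 | 3-ethoxy-1-methyl-4,4-bis(3-methylbut-2-en-1-yl)cyclobut-2-en-1-ol (racemic, formed as its lithium alkoxide) | CCOC1=CC(C)(O)C1(CC=C(C)C)CC=C(C)C | intermediate (not isolated)
11 | 3-methyl-4,4-bis(3-methylbut-2-en-1-yl)cyclobut-2-en-1-one | CC1=CC(=O)C1(CC=C(C)C)CC=C(C)C | intermediate
12 | 2-bromo-6-methoxybenzaldehyde | COc1cccc(Br)c1C=O | starting material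
13 | (S)-2-methylpropane-2-sulfinamide | CC(C)(C)[S@](=O)N | starting material
14 | (S,E)-N-(2-bromo-6-methoxybenzylidene)-2-methylpropane-2-sulfinamide | CC(C)(C)[S@](=O)/N=C/c1c(OC)cccc1Br | intermediate
15 | (trimethylsilyl)acetylene | C#C[Si](C)(C)C | starting material
16 | [(trimethylsilyl)ethynyl]magnesium bromide | C[Si](C)(C)C#C[Mg]Br | intermediate (not isolated)
17 | (S)-N-[(1R)-1-(2-bromo-6-methoxyphenyl)-3-(trimethylsilyl)prop-2-yn-1-yl]-2-methylpropane-2-sulfinamide | CC(C)(C)[S@](=O)N[C@H](C#C[Si](C)(C)C)c1c(OC)cccc1Br | intermediate
18 | (1R)-1-(2-bromo-6-methoxyphenyl)-3-(trimethylsilyl)prop-2-yn-1-amine hydrochloride | N[C@H](C#C[Si](C)(C)C)c1c(OC)cccc1Br.Cl | intermediate (not isolated)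
19 | (S)-4-methoxy-3-[(trimethylsilyl)ethynyl]isoindolin-1-one | COc1cccc2c1[C@@H](C#C[Si](C)(C)C)NC2=O | intermediate
20 | (R)-3-ethynyl-4-methoxyisoindolin-1-one | COc1cccc2c1[C@@H](C#C)NC2=O | intermediate
21 | dilithium salt of (R)-3-(oxidoethynyl)-4-methoxyisoindolin-1-one (ynolate amidate) | COc1cccc2c1[C@@H](C#C[O-])[N-]C2=O.[Li+].[Li+] | intermediate (not isolated)
22 | (R)-4-methoxy-3-{[(triisopropylsilyl)oxy]ethynyl}isoindolin-1-one | COc1cccc2c1[C@@H](C#CO[Si](C(C)C)(C(C)C)C(C)C)NC2=O | intermediate
23 | 3,7-dimethyl-4-(3-methylbut-2-en-1-yl)octa-1,3,6-trien-1-one (vinylketene) | O=C=CC(C)=C(CC=C(C)C)CC=C(C)C | intermediate (not isolated)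
24 | (3S)-4-methoxy-3-{3-[6-methyl-3-(3-methylbut-2-en-1-yl)hepta-2,5-dien-2-yl]-4-oxo-2-[(triisopropylsilyl)oxy]cyclobut-1-en-1-yl}isoindolin-1-one (both epimers at the sp3 ring carbon) | COc1cccc2c1[C@@H](C1=C(O[Si](C(C)C)(C(C)C)C(C)C)C(C(C)=C(CC=C(C)C)CC=C(C)C)C1=O)NC2=O | intermediate (not isolated)
25 | 2-[(1S)-7-methoxy-3-oxoisoindolin-1-yl]-5,9-dimethyl-6-(3-methylbut-2-en-1-yl)-3-[(triisopropylsilyl)oxy]deca-1,3,5,8-tetraen-1-one (dienylketene, ketene carbon cis to the dienyl terminus) | COc1cccc2c1[C@@H](C(=C=O)/C(O[Si](C(C)C)(C(C)C)C(C)C)=C\C(C)=C(CC=C(C)C)CC=C(C)C)NC2=O | intermediate (not isolated)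
26 | (S)-4-methoxy-3-{4-methyl-5,5-bis(3-methylbut-2-en-1-yl)-6-oxo-2-[(triisopropylsilyl)oxy]cyclohexa-1,3-dien-1-yl}isoindolin-1-one | COc1cccc2c1[C@@H](C1=C(O[Si](C(C)C)(C(C)C)C(C)C)C=C(C)C(CC=C(C)C)(CC=C(C)C)C1=O)NC2=O | intermediate
27 | (S)-3-[2-hydroxy-4-methyl-5,5-bis(3-methylbut-2-en-1-yl)-6-oxocyclohexa-1,3-dien-1-yl]-4-methoxyisoindolin-1-one | COc1cccc2c1[C@@H](C1=C(O)C=C(C)C(CC=C(C)C)(CC=C(C)C)C1=O)NC2=O | target

## Step count and risk

Total step count: 11. Longest linear sequence: 7 steps (steps 5 to 11). The cyclobutenone branch (steps 1 to 4) joins at step 10.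

**Step 10 (key step, Proposed new method).** Four processes may interfere:
- Unimolecular cyclization of the vinylketene onto one of its own prenyl alkenes (intramolecular ketene–alkene [2+2]) before the alkyne captures it.
- Slow 4π opening of the 4,4-disubstituted cyclobutenone, which would force higher temperatures.
- At those temperatures, a [3,3] prenyl shift from C5' to C3' followed by aromatization of ring C.
- Acylation of the lactam N–H by ketene.

The fallback uses only known chemistry, sets out from 22 and comes back at 26. Acetyl chloride, Et3N and 6 give 3-ethoxycyclobut-2-en-1-one F1. Methyllithium addition and acid hydrolysis, as in step 4, give 3-methylcyclobut-2-en-1-one F2. Heating F2 with 22 in toluene at 80 °C is an ordinary Danheiser benzannulation, which should give the aromatic (S)-3-{2-hydroxy-4-methyl-6-[(triisopropylsilyl)oxy]phenyl}-4-methoxyisoindolin-1-one F3. Its sodium phenoxide (NaH, toluene) is C-prenylated with 2 ortho to the oxygen to give the 3-prenyl phenol (S)-3-{2-hydroxy-4-methyl-3-(3-methylbut-2-en-1-yl)-6-[(triisopropylsilyl)oxy]phenyl}-4-methoxyisoindolin-1-one F4. A second ortho C-alkylation at the same carbon, under the same non-polar conditions (the known dearomatizing ortho-alkylation of 2,6-disubstituted phenoxides), gives 26. This fallback pays for certainty in the ring synthesis with lower site selectivity in the alkylations.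

**Step 9.** Oxygen transfer to the acetylide may be incomplete in the presence of the poorly soluble amidate dianion. Silylation may be shared between ynolate oxygen and lactam nitrogen. Excess amide base may cause propargyl–allenyl equilibration at C3. The fallback sets out from 20 and comes back at 21, and so at 22. It oxidizes the alkyne electrophilically instead of through its anion. PhI(OH)OTs in CH2Cl2 converts 20 into the alkynyl(phenyl)iodonium tosylate (S)-[(7-methoxy-3-oxoisoindolin-1-yl)ethynyl](phenyl)iodonium 4-methylbenzenesulfonate F5. Catalytic CuOTf in acetonitrile rearranges it to the alkynyl tosylate (R)-(7-methoxy-3-oxoisoindolin-1-yl)ethynyl 4-methylbenzenesulfonate F6. Methyllithium (2 equiv, THF, −78 °C) cleaves F6 at sulfur to ynolate 21, which is silylated as in step 9.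

**Step 3.** Dehydrochlorination of the α-branched acid chloride may be slow, so that acylammonium side reactions and ketene dimerization compete with the cycloaddition. The fallback sets out from 5 (through 7) and comes back at 11, bypassing 9 and step 4. Acid chloride 7 and dimethylamine give N,N,5-trimethyl-2-(3-methylbut-2-en-1-yl)hex-4-enamide F7. Tf2O and 2,4,6-collidine in the presence of propyne generate the keteniminium triflate F8. Its [2+2] with the alkyne (terminal carbon to the iminium carbon) gives the cyclobutenyliminium triflate F9. Aqueous NaHCO3 hydrolyses F9 to 11.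

**Step 6.** Facial selectivity may be poor, because the doubly ortho-substituted aryl group and the alkynyl nucleophile can erode the chelated transition state, or divert the reaction to an open one with the opposite sense. The fallback sets out from 15 and comes back at 20. It reverses the roles so that the aryl group, not the alkyne, is the nucleophile. Formylation of 16 with DMF gives 3-(trimethylsilyl)prop-2-ynal F10. Condensation with (R)-2-methylpropane-2-sulfinamide (Ti(OEt)4) gives (R,E)-2-methyl-N-[3-(trimethylsilyl)prop-2-yn-1-ylidene]propane-2-sulfinamide F11. Bromine–magnesium exchange of methyl 2-bromo-3-methoxybenzoate with i-PrMgCl·LiCl gives [2-methoxy-6-(methoxycarbonyl)phenyl]magnesium chloride F12. Its addition to F11 in toluene/CH2Cl2 at −78 °C, an aryl Grignard addition that follows the chelate model reliably, should give methyl 2-[(1S)-1-{[(R)-tert-butylsulfinyl]amino}-3-(trimethylsilyl)prop-2-yn-1-yl]-3-methoxybenzoate F13. HCl/MeOH and then K2CO3/MeOH remove the sulfinyl group, close the lactam onto the ester and cleave the silyl group to give 20.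

## Further compounds

F1 | step 10 | 3-ethoxycyclobut-2-en-1-one | CCOC1=CC(=O)C1
F2 | step 10 | 3-methylcyclobut-2-en-1-one | CC1=CC(=O)C1
F3 | step 10 | (S)-3-{2-hydroxy-4-methyl-6-[(triisopropylsilyl)oxy]phenyl}-4-methoxyisoindolin-1-one | COc1cccc2c1[C@@H](c1c(O)cc(C)cc1O[Si](C(C)C)(C(C)C)C(C)C)NC2=O
F4 | step 10 | (S)-3-{2-hydroxy-4-methyl-3-(3-methylbut-2-en-1-yl)-6-[(triisopropylsilyl)oxy]phenyl}-4-methoxyisoindolin-1-one | COc1cccc2c1[C@@H](c1c(O)c(CC=C(C)C)c(C)cc1O[Si](C(C)C)(C(C)C)C(C)C)NC2=O
F5 | step 9 | (S)-[(7-methoxy-3-oxoisoindolin-1-yl)ethynyl](phenyl)iodonium 4-methylbenzenesulfonate | COc1cccc2c1[C@@H](C#C[I+]c1ccccc1)NC2=O.Cc1ccc(cc1)S(=O)(=O)[O-]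
F6 | step 9 | (R)-(7-methoxy-3-oxoisoindolin-1-yl)ethynyl 4-methylbenzenesulfonate | COc1cccc2c1[C@@H](C#COS(=O)(=O)c1ccc(C)cc1)NC2=O
F7 | step 3 | N,N,5-trimethyl-2-(3-methylbut-2-en-1-yl)hex-4-enamide | CN(C)C(=O)C(CC=C(C)C)CC=C(C)C
F8 | step 3 | N,N-dimethyl-2,2-bis(3-methylbut-2-en-1-yl)keteniminium triflate | C[N+](C)=C=C(CC=C(C)C)CC=C(C)C.[O-]S(=O)(=O)C(F)(F)F
F9 | step 3 | N-methyl-N-[3-methyl-4,4-bis(3-methylbut-2-en-1-yl)cyclobut-2-en-1-ylidene]methanaminium triflate | C[N+](C)=C1C=C(C)C1(CC=C(C)C)CC=C(C)C.[O-]S(=O)(=O)C(F)(F)F
F10 | step 6 | 3-(trimethylsilyl)prop-2-ynal | C[Si](C)(C)C#CC=O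
F11 | step 6 | (R,E)-2-methyl-N-[3-(trimethylsilyl)prop-2-yn-1-ylidene]propane-2-sulfinamide | CC(C)(C)[S@@](=O)/N=C/C#C[Si](C)(C)C
F12 | step 6 | [2-methoxy-6-(methoxycarbonyl)phenyl]magnesium chloride | COC(=O)c1cccc(OC)c1[Mg]Cl
F13 | step 6 | methyl 2-[(1S)-1-{[(R)-tert-butylsulfinyl]amino}-3-(trimethylsilyl)prop-2-yn-1-yl]-3-methoxybenzoate | CC(C)(C)[S@@](=O)N[C@H](C#C[Si](C)(C)C)c1c(OC)cccc1C(=O)OC
A1 | alternative 1 | 3-hydroxy-4-methoxyisoindolin-1-one | COc1cccc2C(=O)NC(O)c12
A2 | alternative 1 | 3-hydroxy-5-methyl-6,6-bis(3-methylbut-2-en-1-yl)cyclohexa-2,4-dien-1-one | CC1=CC(O)=CC(=O)C1(CC=C(C)C)CC=C(C)C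
A3 | alternative 2 | (S)-3-(2,6-dihydroxy-4-methylphenyl)-4-methoxyisoindolin-1-one | COc1cccc2c1[C@@H](c1c(O)cc(C)cc1O)NC2=O
A4 | alternative 3 | 2-{[2-hydroxy-4-methyl-5,5-bis(3-methylbut-2-en-1-yl)-6-oxocyclohexa-1,3-dien-1-yl]carbonyl}-3-methoxybenzamide | COc1cccc(C(N)=O)c1C(=O)C1=C(O)C=C(C)C(CC=C(C)C)(CC=C(C)C)C1=O
A5 | alternative 3 | 4-methoxy-3-[4-methyl-5,5-bis(3-methylbut-2-en-1-yl)-2,6-dioxocyclohex-3-en-1-ylidene]isoindolin-1-one | COc1cccc2C(=O)NC(=C3C(=O)C=C(C)C(CC=C(C)C)(CC=C(C)C)C3=O)c12
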